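**Strategy.** The route rests on disconnecting both ester-conjugated (E)-Cα=Cβ bonds of the two p-coumaroyl groups on O4 and O5 of the cyclohexane ring, each bond joining an ester α-carbon to the benzylic carbon of a 4-hydroxyphenyl ring. One double Knoevenagel–Doebner condensation of a quinate 4,5-bis(malonic half-ester) with two molecules of 4-hydroxybenzaldehyde should create both alkenes with loss of two CO2, so the migration-prone phenolic cinnamates appear late and need no phenol protection. The precursor is allyl quinate carrying carboxyacetyl esters on the trans O4/O5 pair, a triisopropylsilyl ether on the cis-neighbouring O3 and a free tertiary C1 hydroxyl, built from (−)-quinic acid through a butane-2,3-diacetal.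

Key step: step 6

Remark: quinate names keep the ring configuration of (−)-quinic acid (O1, O3 and O4 on one face, O5 and the carboxyl on the other). A triisopropylsilyl ether is chosen at O3 so that it outlasts the aqueous trifluoroacetic acid of step 4, and the allyl ester is installed after acetal formation because acidic methanol would exchange it.

Step 1
Reactants: 1 (−)-quinic acid
Product: 3 methyl 4,5-O-[(2S,3S)-2,3-dimethoxybutane-2,3-diyl]quinate, via methyl quinate 2 (not isolated)
Conditions: butane-2,3-dione, HC(OMe)3, CSA (cat.), MeOH, reflux
Reagents that add atoms: butane-2,3-dione, CC(=O)C(C)=O; methanol, CO; trimethyl orthoformate, COC(OC)OC (methoxy donor together with methanol, also the water scavenger)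
Why: Fischer esterification and butane-2,3-diacetal formation run under the same acid catalyst; only the trans-diequatorial C4/C5 diol can span the dioxane ring, and its two new acetal carbons should equilibrate to the (S,S) form with both methoxy groups axial (anomeric effect) and both methyl groups equatorial.

Step 2
Reactants: 3 methyl 4,5-O-[(2S,3S)-2,3-dimethoxybutane-2,3-diyl]quinate
Product: 5 allyl 4,5-O-[(2S,3S)-2,3-dimethoxybutane-2,3-diyl]quinate, via potassium carboxylate 4 (not isolated)
Conditions: KOH (1.0 equiv), MeOH/H2O, rt; evaporate; allyl bromide, DMF, rt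
Reagents that add atoms: allyl bromide, C=CCBr
Why: Saponification followed by SN2 O-alkylation of the carboxylate should exchange the ester cleanly, since the diacetal is stable to base and the carboxylate is too weak a base to allylate the C1 and C3 hydroxyls.

Step 3
Reactants: 5 allyl 4,5-O-[(2S,3S)-2,3-dimethoxybutane-2,3-diyl]quinate
Product: 6 allyl 4,5-O-[(2S,3S)-2,3-dimethoxybutane-2,3-diyl]-3-O-(triisopropylsilyl)quinate
Conditions: TIPSOTf (1.3 equiv), 2,6-lutidine, CH2Cl2, 0 °C to rt
Reagents that add atoms: triisopropylsilyl trifluoromethanesulfonate, CC(C)[Si](OS(=O)(=O)C(F)(F)F)(C(C)C)C(C)C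
Why: Silyl triflate silylation should take the secondary axial C3 hydroxyl only, because the tertiary C1 hydroxyl is hindered and deactivated by the neighbouring ester and does not react with so bulky a silyl group.

Step 4
Reactants: 6 allyl 4,5-O-[(2S,3S)-2,3-dimethoxybutane-2,3-diyl]-3-O-(triisopropylsilyl)quinate
Product: 7 allyl 3-O-(triisopropylsilyl)quinate
Conditions: TFA/H2O (9:1), 0 °C to rt, short contact; toluene co-evaporation
Reagents that add atoms: none
Why: Acid-catalysed acetal hydrolysis should free the C4/C5 diol, while the hindered triisopropylsilyl ether and the allyl ester are expected to survive the brief exposure and no stereocentre is touched.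

Step 5
Reactants: 7 allyl 3-O-(triisopropylsilyl)quinate; 8 Meldrum's acid (2.3 equiv)
Product: 9 allyl 3-O-(triisopropylsilyl)-4,5-bis-O-(carboxyacetyl)quinate
Conditions: toluene, 90 °C
Reagents that add atoms: none
Why: Alcoholysis of Meldrum's acid (ring-opening acylation with loss of acetone) should give the malonic half-esters directly on both secondary hydroxyls, the small acylating agent reaching the flanked C4 hydroxyl while the tertiary C1 hydroxyl stays free.

Step 6
Reactants: 9 allyl 3-O-(triisopropylsilyl)-4,5-bis-O-(carboxyacetyl)quinate; 10 4-hydroxybenzaldehyde (3 equiv, two molecules incorporated)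
Product: 11 allyl ester of the 3-O-(triisopropylsilyl) derivative of the target
Conditions: piperidine (0.5 equiv), pyridine, 45 °C
Reagents that add atoms: none
Why: Piperidine condenses with 4-hydroxybenzaldehyde to an iminium ion, the enol of each malonic half-ester adds to it in a Mannich-type step, and the resulting β-amino acid loses CO2 and piperidine in an anti-periplanar decarboxylative elimination, once on each arm. The closest known reaction type is the Knoevenagel–Doebner condensation of malonic half-esters with hydroxybenzaldehydes to hydroxycinnamate esters. No ring is closed and no stereocentre is formed, and the four ring stereocentres are spectators. The (E) geometry at both alkenes should follow from elimination through the conformer that keeps the aryl and ester groups apart and from the greater stability of the conjugated trans ester. The step also needs freedom from acyl migration, which the silyl ether at O3 secures by leaving no neighbouring hydroxyl for the O4 ester to move to. The free phenol only slows the aldehyde, and the tertiary C1 hydroxyl and the allyl ester are inert to the amine at this temperature.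

Step 7
Reactants: 11 allyl ester of the 3-O-(triisopropylsilyl) derivative of the target
Product: 12 3-O-(triisopropylsilyl) derivative of the target
Conditions: Pd(PPh3)4 (5 mol %), morpholine, THF, rt; dilute aqueous HCl work-up
Reagents that add atoms: none
Why: Tsuji–Trost deallylation, in which zerovalent palladium ionises the allyl ester and excess morpholine captures the allyl group faster than the phenols can, should free the acid while the silyl ether at O3 still blocks amine-induced acyl migration.

Step 8
Reactants: 12 3-O-(triisopropylsilyl) derivative of the target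
Product: 13 target
Conditions: HF·pyridine, pyridine, THF, 0 °C to rt
Reagents that add atoms: none
Why: Fluoride-mediated Si–O cleavage in an acidic medium should unmask the C3 hydroxyl without touching the cinnamate esters or alkenes, and the absence of base disfavours migration of the C4 acyl group to O3.

**Compound list**

1 | (−)-quinic acid, (1S,3R,4S,5R)-1,3,4,5-tetrahydroxycyclohexane-1-carboxylic acid | O[C@@H]1[C@H](O)C[C@@](O)(C(=O)O)C[C@H]1O | starting material
2 | methyl quinate | O[C@@H]1[C@H](O)C[C@@](O)(C(=O)OC)C[C@H]1O | intermediate
3 | methyl 4,5-O-[(2S,3S)-2,3-dimethoxybutane-2,3-diyl]quinate (trans-fused dioxane on O4/O5, both OMe axial; C1 and C3 hydroxyls free) | CO[C@@]1(C)O[C@@H]2[C@H](O)C[C@@](O)(C(=O)OC)C[C@H]2O[C@]1(C)OC | intermediate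
4 | potassium 4,5-O-[(2S,3S)-2,3-dimethoxybutane-2,3-diyl]quinate | CO[C@@]1(C)O[C@@H]2[C@H](O)C[C@@](O)(C(=O)[O-])C[C@H]2O[C@]1(C)OC.[K+] | intermediate
5 | allyl 4,5-O-[(2S,3S)-2,3-dimethoxybutane-2,3-diyl]quinate | CO[C@@]1(C)O[C@@H]2[C@H](O)C[C@@](O)(C(=O)OCC=C)C[C@H]2O[C@]1(C)OC | intermediate
6 | allyl 4,5-O-[(2S,3S)-2,3-dimethoxybutane-2,3-diyl]-3-O-(triisopropylsilyl)quinate | CO[C@@]1(C)O[C@@H]2[C@H](O[Si](C(C)C)(C(C)C)C(C)C)C[C@@](O)(C(=O)OCC=C)C[C@H]2O[C@]1(C)OC | intermediate
7 | allyl 3-O-(triisopropylsilyl)quinate (C1, C4 and C5 hydroxyls free) | O[C@@H]1[C@H](O[Si](C(C)C)(C(C)C)C(C)C)C[C@@](O)(C(=O)OCC=C)C[C@H]1O | intermediate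
8 | Meldrum's acid, 2,2-dimethyl-1,3-dioxane-4,6-dione | CC1(C)OC(=O)CC(=O)O1 | starting material
9 | allyl 3-O-(triisopropylsilyl)-4,5-bis-O-(carboxyacetyl)quinate | O=C(CC(=O)O)O[C@@H]1[C@H](O[Si](C(C)C)(C(C)C)C(C)C)C[C@@](O)(C(=O)OCC=C)C[C@H]1OC(=O)CC(=O)O | intermediate
10 | 4-hydroxybenzaldehyde | O=Cc1ccc(O)cc1 | starting material
11 | allyl ester of the 3-O-(triisopropylsilyl) derivative of the target | O=C(/C=C/c1ccc(O)cc1)O[C@@H]1[C@H](O[Si](C(C)C)(C(C)C)C(C)C)C[C@@](O)(C(=O)OCC=C)C[C@H]1OC(=O)/C=C/c1ccc(O)cc1 | intermediate
12 | 3-O-(triisopropylsilyl) derivative of the target | O=C(/C=C/c1ccc(O)cc1)O[C@@H]1[C@H](O[Si](C(C)C)(C(C)C)C(C)C)C[C@@](O)(C(=O)O)C[C@H]1OC(=O)/C=C/c1ccc(O)cc1 | intermediate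
13 | target | O=C(/C=C/c1ccc(O)cc1)O[C@@H]1[C@H](O)C[C@@](O)(C(=O)O)C[C@H]1OC(=O)/C=C/c1ccc(O)cc1 | target

**Step count.** Total: 8 steps. Longest linear sequence: 8 steps, from 1 to 13.

**Steps most likely to fail**

Step 6. The second condensation may stall after the first arm has reacted, a malonyl arm may lose CO2 to an acetate before it meets the slow, phenoxide-deactivated aldehyde, and prolonged contact with the amine may cleave esters. The fallback replaces olefination by classical acylation and sets out from diol 7. Commercial (E)-4-acetoxycinnamic acid is converted with oxalyl chloride (cat. DMF, CH2Cl2) into (E)-4-acetoxycinnamoyl chloride F1. This acylates both hydroxyls of 7 (pyridine, DMAP, CH2Cl2) to give allyl 3-O-(triisopropylsilyl)-4,5-bis-O-[(E)-4-acetoxycinnamoyl]quinate F2. Hydrazinium acetate in DMF at room temperature should then remove only the two phenolic acetates, and the route is rejoined at 11.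

Step 5. Acylation of the flanked C4 hydroxyl may remain incomplete, a half-ester already formed may decarboxylate on heating, and the free C5 hydroxyl may lactonise onto the allyl ester in hot acidic toluene. The fallback introduces the malonyl groups in protected form at low temperature and sets out from 7. Steglich esterification with mono-tert-butyl malonate (DCC, DMAP, CH2Cl2, 0 °C to rt) should give allyl 3-O-(triisopropylsilyl)-4,5-bis-O-(3-tert-butoxy-3-oxopropanoyl)quinate F3. Anhydrous TFA in CH2Cl2 then cleaves the two tert-butyl esters, and the route is rejoined at 9.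

Step 8. Cleavage of the hindered silyl ether may be slow, and during a long reaction or purification of the polar free acid the C4 acyl group may drift to the liberated C3 hydroxyl. The fallback reverses the order of the two unmaskings and sets out from 11. HF·pyridine on the neutral ester should give the target's allyl ester F4, which can be purified on silica. Pd(PPh3)4 with phenylsilane in THF, an amine-free allyl transfer to hydride, then releases the acid, and the route is rejoined at 13.

**Further compounds**

F1 | step 6 | (E)-4-acetoxycinnamoyl chloride | CC(=O)Oc1ccc(/C=C/C(=O)Cl)cc1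
F2 | step 6 | allyl 3-O-(triisopropylsilyl)-4,5-bis-O-[(E)-4-acetoxycinnamoyl]quinate | CC(=O)Oc1ccc(cc1)/C=C/C(=O)O[C@@H]1[C@H](O[Si](C(C)C)(C(C)C)C(C)C)C[C@@](O)(C(=O)OCC=C)C[C@H]1OC(=O)/C=C/c1ccc(OC(C)=O)cc1
F3 | step 5 | allyl 3-O-(triisopropylsilyl)-4,5-bis-O-(3-tert-butoxy-3-oxopropanoyl)quinate | CC(C)(C)OC(=O)CC(=O)O[C@@H]1[C@H](O[Si](C(C)C)(C(C)C)C(C)C)C[C@@](O)(C(=O)OCC=C)C[C@H]1OC(=O)CC(=O)OC(C)(C)C
F4 | step 8 | allyl ester of the target | O=C(/C=C/c1ccc(O)cc1)O[C@@H]1[C@H](O)C[C@@](O)(C(=O)OCC=C)C[C@H]1OC(=O)/C=C/c1ccc(O)cc1
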